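**Retrosynthetic overview**
- Aryl–C(sp) bond: Sonogashira disconnection to 4-hydroxy-3-iodobenzoic acid and a silyl-capped 2-alkyl-1,3-enyne diol.
- C(sp3)–C(sp2) bond at the trisubstituted alkene: Negishi disconnection to an (E)-vinyl iodide and a homoallylic zinc reagent made from 3-bromobut-3-en-1-ol and TMS-acetylene.
- (E)-Vinyl iodide: Zr-catalysed syn-carboalumination/iodination of a chiral terminal alkyne diol, which fixes the alkene geometry.
- Key C(sp3)–C(sp) bond: photoredox decarboxylative ethynylation of the hydroxy-lactone obtained from the L-glutamic-acid-derived lactone ester and MeMgBr; this lactone supplies the only stereocentre.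
- No ring is formed; the benzene ring is purchased.

Assumptions: compound 1 is purchased as the ethyl ester of the L-glutamic-acid-derived lactone acid; a one-pot sequence with a single isolation is counted as one step.

**Route**

Step 1
Reactants: 1, ethyl (S)-5-oxotetrahydrofuran-2-carboxylate; 2, methylmagnesium bromide
Product: 3, (S)-5-(2-hydroxypropan-2-yl)dihydrofuran-2(3H)-one
Conditions: MeMgBr (2.2 equiv), THF, −78 → −20 °C; aq NH4Cl
Reagents that add atoms: methylmagnesium bromide, C[Mg]Br
Why: Double Grignard addition to the exocyclic α-acyloxy ester (and the derived α-acyloxy ketone), which are more electrophilic than the lactone at low temperature; the (S) carbinol centre from the chiral pool is untouched, and any translactonised δ-lactone converges in step 2.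

Step 2
Reactants: 3; 4, 1-[(triisopropylsilyl)ethynyl]-1,2-benziodoxol-3(1H)-one (TIPS-EBX)
Product: 5, (S)-2-methylhept-6-yne-2,3-diol
Conditions: CsOH·H2O (1.0 equiv), MeOH–H2O, rt, concentrate; 4 (1.5 equiv), Ir[dF(CF3)ppy]2(dtbbpy)PF6 (2 mol%), DMF–DCE, 450 nm LEDs, rt; then TBAF, THF, rt (one pot)
Reagents that add atoms: TIPS-EBX, CC(C)[Si](C(C)C)(C(C)C)C#CI1OC(=O)c2ccccc12
Why: Proposed new method: one-pot conversion of a γ-lactone into a homologated terminal alkyne via its unprotected hydroxy-carboxylate — CsOH opens 3 to cesium (S)-4,5-dihydroxy-5-methylhexanoate, excited Ir(III) oxidises the carboxylate by SET, loss of CO2 gives a primary radical two carbons from the stereocentre (which is therefore untouched), the radical adds to the α-carbon of the alkynyl-iodine(III) reagent and expels the 2-iodobenzoyloxy radical (reduced by Ir(II) to close the cycle), and fluoride then cleaves C–Si; the closest known reaction is photoredox decarboxylative alkynylation of free carboxylic acids with EBX reagents, which has not been shown on a lactone used as a masked, unprotected dihydroxy-carboxylate.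

Step 3
Reactants: 5
Product: 8, (3S,6E)-7-iodo-2,6-dimethylhept-6-ene-2,3-diol
Conditions: Me3Al (5 equiv), Cp2ZrCl2 (0.5 equiv), CH2Cl2, 0 °C → rt; then I2, THF, −30 → 0 °C
Reagents that add atoms: trimethylaluminium (6), C[Al](C)C; iodine (7), II
Why: Negishi Zr-catalysed carboalumination adds Me–Al syn across the terminal alkyne (Me to the internal carbon) and iodinolysis proceeds with retention, giving the (E)-trisubstituted vinyl iodide; the diol is carried as its aluminium alkoxide, as with 4-pentyn-1-ol.

Step 4
Reactants: 9, 3-bromobut-3-en-1-ol; 10, ethynyltrimethylsilane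
Product: 11, 3-methylidene-5-(trimethylsilyl)pent-4-yn-1-ol
Conditions: PdCl2(PPh3)2 (3 mol%), CuI (5 mol%), i-Pr2NH, THF, 40 °C
Reagents that add atoms: ethynyltrimethylsilane, C#C[Si](C)(C)C
Why: Sonogashira coupling of a 1,1-disubstituted vinyl bromide builds the 2-substituted 1,3-enyne with the free primary alcohol tolerated.

Step 5
Reactants: 11
Product: 12, (5-iodo-3-methylidenepent-1-yn-1-yl)trimethylsilane
Conditions: I2, PPh3, imidazole, CH2Cl2, 0 °C → rt
Reagents that add atoms: iodine (7), II
Why: Appel iodination of the primary alcohol under neutral conditions leaves the silyl enyne intact.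

Step 6
Reactants: 12; 8
Product: 13, (3S,6E)-2,6-dimethyl-10-methylidene-12-(trimethylsilyl)dodec-6-en-11-yne-2,3-diol
Conditions: 12, Zn dust (TMSCl/BrCH2CH2Br-activated), LiCl, THF, 35 °C; then slow addition (2.5 equiv) to 8, Pd(OAc)2 (3 mol%), SPhos (6 mol%), THF, rt
Reagents that add atoms: none
Why: Negishi sp3–sp2 cross-coupling: Zn inserts only into the alkyl C–I bond, alkylzinc halides tolerate free alcohols under Pd/SPhos, and the alkenyl iodide couples with retention of the E geometry.

Step 7
Reactants: 13; 14, 4-hydroxy-3-iodobenzoic acid
Product: 15, 3-[(6E,10S)-10,11-dihydroxy-7,11-dimethyl-3-methylidenedodec-6-en-1-yn-1-yl]-4-hydroxybenzoic acid (pestalotioquinol F)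
Conditions: TBAF (1.2 equiv), THF, 0 °C; then 14, PdCl2(PPh3)2 (5 mol%), CuI (5 mol%), Et3N (6 equiv), degassed, rt; pH 3 work-up
Reagents that add atoms: none
Why: In-situ C–Si cleavage followed by Sonogashira coupling of the terminal enyne with the aryl iodide (acid carried as its ammonium carboxylate); room temperature is used to suppress 5-endo cyclisation of the o-alkynylphenol to a benzofuran.

**Compound list**

1 | ethyl (S)-5-oxotetrahydrofuran-2-carboxylate | CCOC(=O)[C@@H]1CCC(=O)O1 | starting material
2 | methylmagnesium bromide | C[Mg]Br | starting material (reagent)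
3 | (S)-5-(2-hydroxypropan-2-yl)dihydrofuran-2(3H)-one | CC(C)(O)[C@@H]1CCC(=O)O1 | intermediate
4 | TIPS-EBX | CC(C)[Si](C(C)C)(C(C)C)C#CI1OC(=O)c2ccccc12 | starting material (reagent)
5 | (S)-2-methylhept-6-yne-2,3-diol | C#CCC[C@H](O)C(C)(C)O | intermediate
6 | trimethylaluminium | C[Al](C)C | starting material (reagent)
7 | iodine | II | starting material (reagent)
8 | (3S,6E)-7-iodo-2,6-dimethylhept-6-ene-2,3-diol | I/C=C(\C)CC[C@H](O)C(C)(C)O | intermediate
9 | 3-bromobut-3-en-1-ol | C=C(Br)CCO | starting material
10 | ethynyltrimethylsilane | C#C[Si](C)(C)C | starting material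
11 | 3-methylidene-5-(trimethylsilyl)pent-4-yn-1-ol | C=C(CCO)C#C[Si](C)(C)C | intermediate
12 | (5-iodo-3-methylidenepent-1-yn-1-yl)trimethylsilane | C=C(CCI)C#C[Si](C)(C)C | intermediate
13 | (3S,6E)-2,6-dimethyl-10-methylidene-12-(trimethylsilyl)dodec-6-en-11-yne-2,3-diol | C=C(C#C[Si](C)(C)C)CC/C=C(\C)CC[C@H](O)C(C)(C)O | intermediate
14 | 4-hydroxy-3-iodobenzoic acid | OC(=O)c1ccc(O)c(I)c1 | starting material
15 | pestalotioquinol F | C=C(C#Cc1cc(C(=O)O)ccc1O)CC/C=C(\C)CC[C@H](O)C(C)(C)O | target

**Step count**
Total steps: 7. Longest linear sequence: 5 (steps 1 → 2 → 3 → 6 → 7).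

**Steps most likely to fail**

1. Step 2 (proposed new step). Risks: sluggish oxidation of the unstabilised primary carboxylate, or side reactions of the iodine(III) reagent with the free 1,2-diol. Fallback (known chemistry): convert 3 to the acetonide methyl ester (2,2-dimethoxypropane, MeOH, TsOH), saponify, form the N-hydroxyphthalimide ester, and run the established reductive photoredox alkynylation of redox-active esters with a TIPS-ethynyl phenyl sulfone (Ru(bpy)3 salt, Hantzsch ester, i-Pr2NEt, blue LEDs); TBAF and aqueous HCl then rejoin the route at 5.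

2. Step 6. Risks: protonation of the zinc reagent by the free diol, or instability of the enyne-bearing homoallylic zinc. Fallback: build the enyne from a methyl ketone instead — Cu-mediated conjugate addition of the alkenylalane from 5 to methyl vinyl ketone gives the (E)-γ,δ-unsaturated ketone; then acetonide protection, kinetic enol triflate (KHMDS, PhNTf2), Sonogashira with TMS-acetylene, step 7 and acid deprotection.

3. Step 7. Risks: cyclisation of the free o-alkynylphenol to a benzofuran under Pd/Cu, or Glaser dimerisation. Fallback: attach the arene before fragment union in protected form — Sonogashira of methyl 4-acetoxy-3-iodobenzoate with desilylated 11, Appel iodination, Negishi coupling with 8, then LiOH to remove acetate and methyl ester together.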